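**Retrosynthetic overview**

1. The butenolide is attached last: the C12–C13 bond is cut to a C9‑vinyl decalin triol and 3‑bromofuran‑2(5H)‑one (B‑alkyl Suzuki–Miyaura coupling).
2. The triol is traced back to a ring A cross‑conjugated dienone ester. One dissolving‑metal reductive methylation sets C5–H (trans fusion) and the C4 quaternary centre (ester = C19, axial). Reductions then give the equatorial C3–OH and C19–OH.
3. Key disconnection: ring A is cut at C1–C2 and C4–C5, both made as C=C bonds in one [3+3] cyclocondensation of a ring B β‑keto acetal (C1, C10, C5) with the bis(silyl enol ether) of methyl acetoacetate (C2–C3–C4–C19). The enabling feature is twofold: the C3 oxygen is flanked by C2 and by C4 carrying C19 (an acetoacetate), and C1 and C5 both sit on the hydrogen‑free quaternary C10, so ring A stops at a dienone that cannot aromatize.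
4. The ring B keto acetal is cut to (S)‑4‑[(benzyloxy)methyl]‑2‑methylcyclohex‑2‑enone (vinyl to C9 by conjugate addition, C1 to C10 by Mukaiyama formylation). The enone comes from 3‑(benzyloxy)propanal and ethyl vinyl ketone by organocatalytic Michael addition and aldol condensation, which sets C8.
5. Ring order: ring B first (steps 1–2), ring A second (step 6), the butenolide ring introduced intact last (step 10).

Key step: step 6

Remark: atom numbers follow labdane numbering of the target (ring A = C1–C5, C10; ring B = C5–C10; C17 on C8; C18 and C19 on C4; C20 on C10; C11–C16 side chain).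
Remark: the silyl enol ethers of the acetoacetate fragment are used as E/Z mixtures; the geometry is lost when these carbons become carbonyl carbons, so their SMILES carry no double‑bond descriptor.

**Route**

Step 1
Reactants: 1 3‑(benzyloxy)propanal; 2 pent‑1‑en‑3‑one (ethyl vinyl ketone)
Product: 3 (2R)‑2‑[(benzyloxy)methyl]‑5‑oxoheptanal
Conditions: (R)‑α,α‑diphenylprolinol trimethylsilyl ether (10 mol %), ethyl 3,4‑dihydroxybenzoate (20 mol %), neat, 4 °C
Reagents that add atoms: none
Why: Enamine‑catalysed asymmetric Michael addition of the aldehyde to the vinyl ketone; the diarylmethyl group of the (R)‑catalyst shields one face of the E‑enamine, so the enone should be attacked from the open face to give the (2R) centre that becomes C8 (8S in the target).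

Step 2
Reactants: 3 (2R)‑2‑[(benzyloxy)methyl]‑5‑oxoheptanal
Product: 4 (4S)‑4‑[(benzyloxy)methyl]‑2‑methylcyclohex‑2‑en‑1‑one
Conditions: p‑TsOH·H2O (10 mol %), toluene, 60 °C
Reagents that add atoms: none
Why: Acid‑catalysed intramolecular aldol condensation (6‑(enolendo)‑exo‑trig); only the ethyl ketone methylene can reach the aldehyde in a six‑membered ring, acid avoids β‑elimination of the benzyloxy group, and the C8 centre is not touched.

Step 3
Reactants: 4 (4S)‑4‑[(benzyloxy)methyl]‑2‑methylcyclohex‑2‑en‑1‑one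
Product: 5 {[(3R,4S)‑4‑[(benzyloxy)methyl]‑3‑ethenyl‑2‑methylcyclohex‑1‑en‑1‑yl]oxy}(trimethyl)silane
Conditions: vinylMgBr (1.5 equiv), CuBr·SMe2 (10 mol %), TMSCl (2.5 equiv), THF, −78 °C; Et3N, pentane work‑up
Reagents that add atoms: vinylmagnesium bromide, C=C[Mg]Br; chlorotrimethylsilane, C[Si](C)(C)Cl
Why: Copper‑catalysed conjugate addition of the vinyl Grignard reagent with in situ O‑silylation should deliver the vinyl group to C9 anti to the C8 substituent (the usual trans outcome for 4‑substituted cyclohexenones) and fixes the enol ether at C5=C10.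

Step 4
Reactants: 5 {[(3R,4S)‑4‑[(benzyloxy)methyl]‑3‑ethenyl‑2‑methylcyclohex‑1‑en‑1‑yl]oxy}(trimethyl)silane
Product: 6 (2R,3R,4S)‑4‑[(benzyloxy)methyl]‑2‑(dimethoxymethyl)‑3‑ethenyl‑2‑methylcyclohexan‑1‑one
Conditions: HC(OMe)3 (3 equiv), TMSOTf (10 mol %), CH2Cl2, −78 °C
Reagents that add atoms: trimethyl orthoformate, COC(OC)OC
Why: Mukaiyama‑type reaction of the silyl enol ether with the dimethoxycarbenium ion forms the quaternary C10; the C9 vinyl group lies pseudoaxial next to the fully substituted enol carbon (A(1,2) strain), so the small electrophile should enter from the opposite face, leaving C1 trans and the methyl group cis to the vinyl group.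

Step 5
Reactants: 7 methyl 3‑(trimethylsilyloxy)but‑2‑enoate
Product: 9 1‑methoxy‑1,3‑bis(trimethylsilyloxy)buta‑1,3‑diene, via lithium dienolate 8 (not isolated)
Conditions: LiN(i‑Pr)2 (1.1 equiv), THF, −78 °C; TMSCl (1.2 equiv), −78 → 0 °C
Reagents that add atoms: chlorotrimethylsilane, C[Si](C)(C)Cl
Why: γ‑Deprotonation of the silyloxy crotonate and O‑silylation of the dienolate gives the 1,3‑bis(silyl enol ether), a masked acetoacetate 1,3‑dianion.

Step 6
Reactants: 6 (2R,3R,4S)‑4‑[(benzyloxy)methyl]‑2‑(dimethoxymethyl)‑3‑ethenyl‑2‑methylcyclohexan‑1‑one; 9 1‑methoxy‑1,3‑bis(trimethylsilyloxy)buta‑1,3‑diene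
Product: 12 methyl (4aS,5R,6S)‑6‑[(benzyloxy)methyl]‑5‑ethenyl‑4a‑methyl‑2‑oxo‑2,4a,5,6,7,8‑hexahydronaphthalene‑1‑carboxylate, via open‑chain methoxy keto ester 10 (not isolated), via bicyclic ketol 11 (not isolated)
Conditions: 9 (1.5 equiv), TiCl4 (2.2 equiv), CH2Cl2, −78 → 20 °C; aq NaHCO3
Reagents that add atoms: none
Why: TiCl4 ionizes the acetal of 6 to an oxocarbenium ion at C1, which is captured by the terminal carbon of 9 (vinylogous Mukaiyama aldol, C1–C2); the titanium‑bound β‑keto ester then adds through its central carbon C4 to the titanium‑activated C5 ketone, and loss of titanium‑bound hydroxide and of methanol (both β to the C3 ketone) gives the dienone. The closest known reaction type is the [3+3] cyclocondensation of 1,3‑bis(silyl enol ethers) with β‑keto acetals and other 1,3‑dielectrophiles, including 2,2‑disubstituted ones; here the quaternary C10 stops the usual aromatization at the cyclohexadienone stage. Ring A is closed by a 6‑(enolendo)‑exo‑trig aldol (intramolecular Knoevenagel) closure. No stereocentre is created, since both new bonds finish as double bonds (C1=C2 and C4=C5), and the C8, C9 and C10 centres lie outside the reacting carbons and are retained. The step needs chemo‑ and regioselectivity (terminal diene carbon to C1, central carbon to C5); this is secured by the much higher electrophilicity of the oxocarbenium ion over the neopentyl ketone and by the fact that only the six‑membered closure is open to C4. Ring closure should precede loss of methanol because C1 stays tetrahedral until the titanium aldolate has formed, so no E‑enone that could not cyclize should arise.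

Step 7
Reactants: 12 methyl (4aS,5R,6S)‑6‑[(benzyloxy)methyl]‑5‑ethenyl‑4a‑methyl‑2‑oxo‑2,4a,5,6,7,8‑hexahydronaphthalene‑1‑carboxylate
Product: 14 methyl (1S,4aS,5R,6S,8aS)‑5‑ethenyl‑6‑(hydroxymethyl)‑1,4a‑dimethyl‑2‑oxo‑1,2,4a,5,6,7,8,8a‑octahydronaphthalene‑1‑carboxylate, via dilithium dienolate alkoxide 13 (not isolated)
Conditions: Li (6 equiv), NH3(l)/THF, t‑BuOH (1 equiv), −78 °C; isoprene; MeI (10 equiv), −78 → −33 °C; NH4Cl
Reagents that add atoms: iodomethane, CI
Why: Dissolving‑metal (Birch‑type) reductive alkylation: lithium in ammonia should reduce only the more electron‑poor, ester‑bearing C4=C5 bond of the cross‑conjugated dienone (the resulting dienolate resists further reduction), axial protonation at C5 gives the trans ring fusion, methyl iodide alkylates C4 from the face opposite the axial C10 methyl group so that the ester becomes axial and cis to C20, and the benzyl ether is cleaved in the same operation.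

Step 8
Reactants: 14 methyl (1S,4aS,5R,6S,8aS)‑5‑ethenyl‑6‑(hydroxymethyl)‑1,4a‑dimethyl‑2‑oxo‑1,2,4a,5,6,7,8,8a‑octahydronaphthalene‑1‑carboxylate
Product: 15 methyl (1S,4aS,5R,6S,8aS)‑5‑ethenyl‑6‑(hydroxymethyl)‑1,4a‑dimethyl‑2‑oxodecahydronaphthalene‑1‑carboxylate
Conditions: Cu(OAc)2·H2O (5 mol %), 1,2‑bis(diphenylphosphino)benzene (5 mol %), Me(EtO)2SiH (2.5 equiv), t‑BuOH (2.5 equiv), toluene, rt; aq NH4F
Reagents that add atoms: none
Why: Copper hydride‑catalysed conjugate reduction is selective for the C1=C2 enone over the isolated vinyl group and the ester, and forms no stereocentre.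

Step 9
Reactants: 15 methyl (1S,4aS,5R,6S,8aS)‑5‑ethenyl‑6‑(hydroxymethyl)‑1,4a‑dimethyl‑2‑oxodecahydronaphthalene‑1‑carboxylate
Product: 16 (1R,2R,4aS,5R,6S,8aS)‑5‑ethenyl‑1,6‑bis(hydroxymethyl)‑1,4a‑dimethyldecahydronaphthalen‑2‑ol
Conditions: LiAlH4 (5 equiv), THF, 0 °C → reflux; aq NaOH work‑up
Reagents that add atoms: none
Why: Hydride reduction of the ketone and the neopentyl ester; axial attack on the C3 carbonyl, from the face opposite the axial C4 ester, should give the equatorial alcohol, cis to C19.

Step 10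
Reactants: 16 (1R,2R,4aS,5R,6S,8aS)‑5‑ethenyl‑1,6‑bis(hydroxymethyl)‑1,4a‑dimethyldecahydronaphthalen‑2‑ol; 17 3‑bromofuran‑2(5H)‑one
Product: 19 14‑deoxy‑17‑hydroxyandrographolide, via tetraboryl adduct 18 (not isolated)
Conditions: 9‑BBN (5 equiv), THF, 0 °C → rt; then 3 M aq K3PO4, 17 (1.5 equiv), PdCl2(dppf) (10 mol %), AsPh3 (10 mol %), DMF, rt → 45 °C
Reagents that add atoms: none
Why: Anti‑Markovnikov hydroboration of the terminal vinyl group (the hydroxyls are carried as borinates that hydrolyse in the aqueous base) followed by B‑alkyl Suzuki–Miyaura coupling with the α‑bromobutenolide forms C12–C13 without touching any stereocentre.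

**Compound list**

1 | 3‑(benzyloxy)propanal | O=CCCOCc1ccccc1 | starting material
2 | pent‑1‑en‑3‑one | C=CC(=O)CC | starting material
3 | (2R)‑2‑[(benzyloxy)methyl]‑5‑oxoheptanal | CCC(=O)CC[C@H](COCc1ccccc1)C=O | intermediate
4 | (4S)‑4‑[(benzyloxy)methyl]‑2‑methylcyclohex‑2‑en‑1‑one | O=C1CC[C@H](COCc2ccccc2)C=C1C | intermediate
5 | {[(3R,4S)‑4‑[(benzyloxy)methyl]‑3‑ethenyl‑2‑methylcyclohex‑1‑en‑1‑yl]oxy}(trimethyl)silane | C[Si](C)(C)OC1=C(C)[C@H](C=C)[C@@H](COCc2ccccc2)CC1 | intermediate
6 | (2R,3R,4S)‑4‑[(benzyloxy)methyl]‑2‑(dimethoxymethyl)‑3‑ethenyl‑2‑methylcyclohexan‑1‑one | O=C1CC[C@H](COCc2ccccc2)[C@@H](C=C)[C@]1(C)C(OC)OC | intermediate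
7 | methyl 3‑(trimethylsilyloxy)but‑2‑enoate (E/Z mixture) | COC(=O)C=C(C)O[Si](C)(C)C | starting material
8 | lithium dienolate of 7 (not isolated) | [Li+].COC([O-])=CC(=C)O[Si](C)(C)C | intermediate
9 | 1‑methoxy‑1,3‑bis(trimethylsilyloxy)buta‑1,3‑diene (E/Z mixture) | COC(O[Si](C)(C)C)=CC(=C)O[Si](C)(C)C | intermediate
10 | methyl 5‑[(1R,2R,3S)‑3‑[(benzyloxy)methyl]‑2‑ethenyl‑1‑methyl‑6‑oxocyclohexyl]‑5‑methoxy‑3‑oxopentanoate, C5 epimers (not isolated) | COC(=O)CC(=O)CC(OC)[C@@]1(C)[C@H](C=C)[C@@H](COCc2ccccc2)CCC1=O | intermediate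
11 | methyl (4aR,5R,6S)‑6‑[(benzyloxy)methyl]‑5‑ethenyl‑8a‑hydroxy‑4‑methoxy‑4a‑methyl‑2‑oxodecahydronaphthalene‑1‑carboxylate, mixture at C1, C4 and C8a (not isolated) | COC(=O)C1C(=O)CC(OC)[C@@]2(C)[C@H](C=C)[C@@H](COCc3ccccc3)CCC12O | intermediate
12 | methyl (4aS,5R,6S)‑6‑[(benzyloxy)methyl]‑5‑ethenyl‑4a‑methyl‑2‑oxo‑2,4a,5,6,7,8‑hexahydronaphthalene‑1‑carboxylate | COC(=O)C1=C2CC[C@H](COCc3ccccc3)[C@@H](C=C)[C@]2(C)C=CC1=O | intermediate
13 | dilithium salt (C3 enolate, C17 alkoxide) of the reduced, debenzylated keto ester (not isolated) | [Li+].[Li+].COC(=O)C1=C([O-])C=C[C@@]2(C)[C@H](C=C)[C@@H](C[O-])CC[C@H]12 | intermediate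
14 | methyl (1S,4aS,5R,6S,8aS)‑5‑ethenyl‑6‑(hydroxymethyl)‑1,4a‑dimethyl‑2‑oxo‑1,2,4a,5,6,7,8,8a‑octahydronaphthalene‑1‑carboxylate | C[C@]1(C(=O)OC)[C@H]2CC[C@H](CO)[C@@H](C=C)[C@]2(C)C=CC1=O | intermediate
15 | methyl (1S,4aS,5R,6S,8aS)‑5‑ethenyl‑6‑(hydroxymethyl)‑1,4a‑dimethyl‑2‑oxodecahydronaphthalene‑1‑carboxylate | C[C@]1(C(=O)OC)[C@H]2CC[C@H](CO)[C@@H](C=C)[C@]2(C)CCC1=O | intermediate
16 | (1R,2R,4aS,5R,6S,8aS)‑5‑ethenyl‑1,6‑bis(hydroxymethyl)‑1,4a‑dimethyldecahydronaphthalen‑2‑ol | C[C@]1(CO)[C@H]2CC[C@H](CO)[C@@H](C=C)[C@]2(C)CC[C@H]1O | intermediate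
17 | 3‑bromofuran‑2(5H)‑one | O=C1OCC=C1Br | starting material
18 | B‑alkyl‑9‑BBN adduct of 16 at C12, the three hydroxyls as 9‑BBN borinates (not isolated) | C[C@]1(COB3C4CCCC3CCC4)[C@H]2CC[C@H](COB3C4CCCC3CCC4)[C@@H](CCB3C4CCCC3CCC4)[C@]2(C)CC[C@H]1OB1C2CCCC1CCC2 | intermediate
19 | 14‑deoxy‑17‑hydroxyandrographolide, 3‑{2‑[(1R,2S,4aS,5R,6R,8aS)‑6‑hydroxy‑2,5‑bis(hydroxymethyl)‑5,8a‑dimethyldecahydronaphthalen‑1‑yl]ethyl}furan‑2(5H)‑one | C[C@]1(CO)[C@H]2CC[C@H](CO)[C@@H](CCC3=CCOC3=O)[C@]2(C)CC[C@H]1O | target

**Step count**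

Total steps: 10. Longest linear sequence: 9 (steps 1–4 and 6–10); step 5 is a one‑step branch.

**Steps most likely to fail, with fallbacks**

Step 6. What may go wrong: methanol may be lost from the first adduct before the β‑keto ester carbon has closed onto the hindered C5 ketone, leaving an E‑enone that cannot cyclize; the diene may also be protodesilylated by adventitious HCl. The fallback makes the two bonds in separate operations under different activation. It sets out from 6 and 9: a TMSOTf‑catalysed (10 mol %) vinylogous Mukaiyama addition in CH2Cl2 at −78 °C is stopped at the open‑chain stage and worked up with aqueous NaHCO3 to give methoxy keto ester 10, now isolated. Intramolecular Knoevenagel condensation with TiCl4 and pyridine in THF at 0 °C closes ring A while C1 is still tetrahedral and should give the methoxy enone ester F1. Elimination of methanol with DBU in toluene at 60 °C comes back to the route at 12.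

Step 4. What may go wrong: poor facial selectivity in forming the quaternary carbon. In the conformer with a pseudoaxial vinyl group the C8 substituent becomes syn‑axial to the incoming electrophile, so attack syn to the vinyl group may compete. The fallback replaces substrate control by reagent control. It sets out from 5: catalytic asymmetric hydroxymethylation with aqueous formaldehyde, Sc(OTf)3 (10 mol %) and an enantiopure 2,2'‑bipyridine diol ligand in DME/H2O at −20 °C should give the hydroxymethyl ketone F2; the ligand enantiomer is chosen to reinforce delivery anti to the vinyl group. Oxidation (DMP, NaHCO3, CH2Cl2) should give the keto aldehyde F3, and acetalization (HC(OMe)3, MeOH, PPTS) comes back to the route at 6.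

Step 7. What may go wrong: over‑reduction once debenzylation builds up lithium amide, proton quench of the dienolate before alkylation, or consumption of the electrophile by amide and alkoxide. The fallback separates reduction from alkylation. It sets out from 12: the lithium/ammonia reduction is quenched with solid NH4Cl instead of MeI, which should give the unmethylated β‑keto ester F4 with the benzyl group already cleaved. C‑Methylation of this doubly activated carbon as its thermodynamic enolate (MeI, K2CO3, acetone, rt) deprotonates neither the primary alcohol nor the other ketone α‑position, should again place the methyl group anti to the C10 methyl group, and comes back to the route at 14.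

**Further compounds**

F1 | step 6 | methoxy enone ester: methyl 6‑[(benzyloxy)methyl]‑5‑ethenyl‑4‑methoxy‑4a‑methyl‑2‑oxo‑2,3,4,4a,5,6,7,8‑octahydronaphthalene‑1‑carboxylate, ring B configuration as in 12, C4 epimers | COC(=O)C1=C2CC[C@H](COCc3ccccc3)[C@@H](C=C)[C@]2(C)C(OC)CC1=O
F2 | step 4 | hydroxymethyl ketone: 4‑[(benzyloxy)methyl]‑3‑ethenyl‑2‑(hydroxymethyl)‑2‑methylcyclohexan‑1‑one, configuration as in 6 | O=C1CC[C@H](COCc2ccccc2)[C@@H](C=C)[C@]1(C)CO
F3 | step 4 | keto aldehyde: 3‑[(benzyloxy)methyl]‑2‑ethenyl‑1‑methyl‑6‑oxocyclohexane‑1‑carbaldehyde, configuration as in 6 | O=C1CC[C@H](COCc2ccccc2)[C@@H](C=C)[C@]1(C)C=O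
F4 | step 7 | unmethylated β‑keto ester: methyl 5‑ethenyl‑6‑(hydroxymethyl)‑4a‑methyl‑2‑oxo‑1,2,4a,5,6,7,8,8a‑octahydronaphthalene‑1‑carboxylate, trans‑fused, ring B configuration as in 14, C1 epimers | COC(=O)C1[C@H]2CC[C@H](CO)[C@@H](C=C)[C@]2(C)C=CC1=O
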